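The carbocycle spiro-fused at the ketal carbon (ketal C, prenyl-bearing CH, two C=O, two sp2 carbons shared with the 2H-pyran) is a 2-oxy-1,4-benzoquinone trapped as a ketal-lactone. The target is therefore cut into the caged hydroxy acid and a pyrano-hydroxyquinone, i.e. an oxidised 5,7-dihydroxychromene. The key step makes that benzene ring in one operation from a 2H-pyran ester and an aliphatic ester: vinylogous Claisen acylation, Dieckmann closure between the prenyl-bearing carbon and the ring-ester carbonyl, aromatisation. Teuber oxidation, a Claisen/Diels–Alder cascade to the cage and a final esterification/oxa-Michael spiroketalisation complete the route.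

Key step: step 3

Remark (assumption): the configurations at the ketal carbon and at the neighbouring prenyl-bearing CH are taken to be the thermodynamically preferred ones, because both centres can equilibrate (retro-oxa-Michael/re-addition, enolisation); step 14 relies on this.
Remark: 18 and 19 are racemic; 19 is drawn as the enantiomer that is carried on. Cage compounds are named as 4-oxatricyclo[4.3.1.0^3,7]decanes; the SMILES in the list is decisive for configuration.

Step 1
Reactants: 1 methyl acetoacetate; 2 3-methylbut-2-enal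
Product: 4 methyl 2,2,6-trimethyl-2H-pyran-5-carboxylate, via Knoevenagel dienone 3 (not isolated)
Conditions: ethylenediammonium diacetate (10 mol %), MeOH, rt to 50 °C
Reagents that add atoms: none
Why: Knoevenagel condensation gives 1-oxatriene 3, which closes by oxa-6π electrocyclisation through the ketone oxygen (formal [3+3]); the gem-dimethyl terminus and the conjugated ester should hold the valence equilibrium on the 2H-pyran side.

Step 2
Reactants: 5 2-methylbut-3-en-2-ol; 6 triethyl orthoacetate
Product: 8 ethyl 5-methylhex-4-enoate, via ketene acetal 7 (not isolated)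
Conditions: EtCO2H (cat.), 140 °C, EtOH distilled off
Reagents that add atoms: none
Why: Johnson–Claisen rearrangement: acid-catalysed exchange gives mixed ketene acetal 7, whose [3,3] shift turns the tertiary allyl unit into the γ,δ-unsaturated ester with the trisubstituted (prenyl-type) olefin.

Step 3
Reactants: 4 methyl 2,2,6-trimethyl-2H-pyran-5-carboxylate; 8 ethyl 5-methylhex-4-enoate
Product: 10 2,2-dimethyl-6-(3-methylbut-2-en-1-yl)-2H-chromene-5,7-diol, via keto ester 9 (not isolated)
Conditions: 4 (2 equiv), LDA (2 equiv), THF, −78 °C; 8 (1 equiv), −78 to −20 °C; LDA (2.2 equiv), −78 °C to rt; 1 M HCl (excess 4 is recovered)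
Reagents that add atoms: none
Why: LDA deprotonates the 6-methyl group of 4 (vinylogous to the ester) and the extended enolate undergoes Claisen acylation at that carbon with ester 8 to give keto ester 9 as its enolate; the second portion of LDA deprotonates the α′-CH2 (the carbon bearing the prenyl CH2), this carbanion attacks the ring-ester carbonyl, methoxide is lost and the resulting cyclohexenedione tautomerises to resorcinol 10. The closest known reaction type is the tandem Claisen/Dieckmann annulation of o-toluate anions with esters to naphthalene-1,3-diols, the laboratory counterpart of polyketide Claisen cyclisation to phloroglucinols. The ring closes in a 6-(enolendo)-exo-trig mode on the ester C=O. No stereocentre is formed; the substitution pattern (ester carbon becomes C-5 with OH between the pyran carbon and the prenyl carbon, ketone carbon becomes C-7 with OH, former methyl becomes C-8 with H) follows from connectivity alone. The selectivity needed is C- over O-cyclisation (enol-lactone/pyranone formation), which should be secured by the far more nucleophilic dianion carbanion, by the cis disposition of ester and side chain on the pyran C5=C6 bond and by irreversible aromatisation.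

Step 4
Reactants: 10 2,2-dimethyl-6-(3-methylbut-2-en-1-yl)-2H-chromene-5,7-diol
Product: 11 7-hydroxy-2,2-dimethyl-6-(3-methylbut-2-en-1-yl)-2H-chromene-5,8-dione
Conditions: (KO3S)2NO (2.2 equiv), KH2PO4 buffer (pH 6), acetone/H2O, 0 °C to rt
Reagents that add atoms: potassium nitrosodisulfonate (Fremy's salt), [K+].[K+].[O]N(S(=O)(=O)[O-])S(=O)(=O)[O-]
Why: Teuber oxidation: the phenoxyl radical is trapped by a second nitroxide at C-8, the only unsubstituted ring position (para to 5-OH, ortho to 7-OH), and collapse gives the p-quinone with the 7-oxygen left as the vinylogous-acid OH; the neutral buffer should spare the chromene and prenyl olefins.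

Step 5
Reactants: 5 2-methylbut-3-en-2-ol
Product: 12 tert-butyl 2-methylbut-3-en-2-yl carbonate
Conditions: n-BuLi, THF, 0 °C; Boc2O, 0 °C to rt; H2O
Reagents that add atoms: di-tert-butyl dicarbonate, CC(C)(C)OC(=O)OC(=O)OC(C)(C)C
Why: alkoxycarbonylation of the lithium alkoxide of the tertiary allylic alcohol gives the mixed carbonate that serves as the 1,1-dimethylallyl donor.

Step 6
Reactants: 13 2,3,4-trihydroxybenzaldehyde; 12 tert-butyl 2-methylbut-3-en-2-yl carbonate
Product: 14 2-hydroxy-3,4-bis[(2-methylbut-3-en-2-yl)oxy]benzaldehyde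
Conditions: 12 (2.3 equiv), Pd(PPh3)4 (5 mol %), THF, 0 °C, short reaction time
Reagents that add atoms: none
Why: Tsuji–Trost O-allylation: decarboxylative ionisation gives the 1,1-dimethylallyl–Pd cation and tert-butoxide, the 4- and 3-phenoxides attack the more substituted allyl terminus under kinetic control (low temperature) to give the tertiary ethers, and the formyl-chelated 2-OH is expected to react last and stay free.

Step 7
Reactants: 14 2-hydroxy-3,4-bis[(2-methylbut-3-en-2-yl)oxy]benzaldehyde
Product: 16 2,5-dihydroxy-3,4-bis[(2-methylbut-3-en-2-yl)oxy]benzaldehyde, via formylquinone 15 (not isolated)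
Conditions: (KO3S)2NO (2.5 equiv), KH2PO4 buffer, acetone/H2O, 0 °C to rt; extraction into EtOAc, then aq. Na2S2O4, rt
Reagents that add atoms: potassium nitrosodisulfonate (Fremy's salt), [K+].[K+].[O]N(S(=O)(=O)[O-])S(=O)(=O)[O-]
Why: Teuber oxidation puts oxygen at C-5, the only open position para to the free 2-OH (both ortho positions are substituted), and the electrophilic formylquinone 15 is reduced at once by dithionite to the hydroquinone without acid or base that would harm the tertiary allyl ethers.

Step 8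
Reactants: 16 2,5-dihydroxy-3,4-bis[(2-methylbut-3-en-2-yl)oxy]benzaldehyde
Product: 17 2,5-bis[(tert-butyldimethylsilyl)oxy]-3,4-bis[(2-methylbut-3-en-2-yl)oxy]benzaldehyde
Conditions: TBSCl (3 equiv), imidazole, DMAP (cat.), DMF, rt to 40 °C
Reagents that add atoms: tert-butyldimethylsilyl chloride, CC(C)(C)[Si](C)(C)Cl
Why: silylation of both phenols (Corey protocol) blocks enolisation of the later dienone and supplies the two bridgehead oxygens of the cage in a form that can be removed without base.

Step 9
Reactants: 17 2,5-bis[(tert-butyldimethylsilyl)oxy]-3,4-bis[(2-methylbut-3-en-2-yl)oxy]benzaldehyde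
Product: 19 rac-(1R*,3R*,6S*,7S*)-1,7-bis[(tert-butyldimethylsilyl)oxy]-5,5-dimethyl-3-(3-methylbut-2-en-1-yl)-2-oxo-4-oxatricyclo[4.3.1.0^3,7]dec-8-ene-8-carbaldehyde, via Claisen dienone 18 (not isolated)
Conditions: degassed toluene (0.02 M), BHT (cat.), 110 °C, sealed tube
Reagents that add atoms: none
Why: Claisen/Diels–Alder cascade: the allyl ether para to the formyl group (most polarised C–O bond) shifts [3,3] to C-3 to give dienone 18 (shifts to other positions are reversible and unproductive), and its siloxy-substituted diene is trapped by the vinyl group of the remaining tethered 1,1-dimethylallyl ether in an intramolecular Diels–Alder reaction; the short tether allows only one cage geometry, so the four stereocentres are set relative to one another and 19 is racemic.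

Step 10
Reactants: 19 racemic cage enal; 20 (1R,2R)-N,N'-dimethyl-1,2-diphenylethane-1,2-diamine
Product: 21 (4R,5R)-1,3-dimethyl-4,5-diphenylimidazolidin-2-yl derivative of the (1R,3R,6S,7S)-cage (aminal at C-8)
Conditions: 20 (1.05 equiv), 4 Å MS, CH2Cl2, rt; silica gel chromatography to separate the two diastereomers
Reagents that add atoms: none
Why: uncatalysed aminal formation from an aldehyde and a C2-symmetric secondary 1,2-diamine creates no new stereocentre, so the two enantiomers of 19 become two diastereomers that should be separable on silica; the diastereomer with the cage configuration of the target (to be assigned by X-ray) is carried on, which fixes the absolute configuration of all four cage centres.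

Step 11
Reactants: 21 aminal of the (1R,3R,6S,7S)-cage
Product: 22 (1R,3R,6S,7S)-1,7-bis[(tert-butyldimethylsilyl)oxy]-5,5-dimethyl-3-(3-methylbut-2-en-1-yl)-2-oxo-4-oxatricyclo[4.3.1.0^3,7]dec-8-ene-8-carbaldehyde
Conditions: 2% aq. HCl/Et2O (two-phase), 0 °C
Reagents that add atoms: water, O
Why: aminal hydrolysis under very mild aqueous acid is far faster than cleavage of the hindered tertiary silyl ethers, and the diamine is recovered from the aqueous phase.

Step 12
Reactants: 22 enantiopure cage enal
Product: 23 (1R,3R,6S,7S)-1,7-bis[(tert-butyldimethylsilyl)oxy]-5,5-dimethyl-3-(3-methylbut-2-en-1-yl)-2-oxo-4-oxatricyclo[4.3.1.0^3,7]dec-8-ene-8-carboxylic acid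
Conditions: NaClO2, NaH2PO4, 2-methylbut-2-ene, t-BuOH/H2O, rt
Reagents that add atoms: sodium chlorite, [Na+].[O-]Cl=O
Why: Pinnick oxidation converts the conjugated aldehyde to the acid at pH 3–4, and the olefin scavenger should protect the prenyl group from hypochlorite.

Step 13
Reactants: 23 bis-silyl cage acid
Product: 24 (1R,3R,6R,7S)-1,7-dihydroxy-5,5-dimethyl-3-(3-methylbut-2-en-1-yl)-2-oxo-4-oxatricyclo[4.3.1.0^3,7]dec-8-ene-8-carboxylic acid
Conditions: HF·pyridine, pyridine/THF, 0 °C to rt
Reagents that add atoms: none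
Why: fluoride-assisted Si–O cleavage under buffered, non-basic conditions frees both tertiary alcohols without forming alkoxides, so the β-hydroxy ketone (retro-aldol) and α-ketol (acyloin shift) arrays are not exposed to base.

Step 14
Reactants: 24 cage hydroxy acid; 11 7-hydroxy-2,2-dimethyl-6-(3-methylbut-2-en-1-yl)-2H-chromene-5,8-dione
Product: 26 CNP0222516.1 (target), via acyloxyquinone 25 (not isolated)
Conditions: DCC (1.2 equiv), DMAP (cat.), CH2Cl2, 0 °C to rt; then Et3N (cat.), rt
Reagents that add atoms: none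
Why: Steglich esterification of the vinylogous-acid OH of 11 gives acyloxyquinone 25, whose ester-bearing carbon is the β-carbon of the quinone enone, so the tertiary cage OH adds 6-exo-trig (intramolecular oxa-Michael, as in the second addition of ynone spiroketalisations and in alkoxy exchange of alkoxyquinones) and the enol ketonises; the ketal carbon and the α-CH are set under thermodynamic control (retro-oxa-Michael/re-addition and enolisation with Et3N), which should place the prenyl group anti to the bulky cage-bearing ketal oxygen as in the target.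

Compound list
1 | methyl acetoacetate | CC(=O)CC(=O)OC | starting material
2 | 3-methylbut-2-enal | CC(C)=CC=O | starting material
3 | methyl 2-acetyl-5-methylhexa-2,4-dienoate (Knoevenagel dienone) | COC(=O)C(=CC=C(C)C)C(C)=O | intermediate (not isolated)
4 | methyl 2,2,6-trimethyl-2H-pyran-5-carboxylate | COC(=O)C1=C(C)OC(C)(C)C=C1 | intermediate
5 | 2-methylbut-3-en-2-ol | CC(C)(O)C=C | starting material
6 | triethyl orthoacetate | CCOC(C)(OCC)OCC | starting material
7 | 1-ethoxy-1-[(2-methylbut-3-en-2-yl)oxy]ethene (ketene acetal) | C=C(OCC)OC(C)(C)C=C | intermediate (not isolated)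
8 | ethyl 5-methylhex-4-enoate | CCOC(=O)CCC=C(C)C | intermediate
9 | methyl 2,2-dimethyl-6-(6-methyl-2-oxohept-5-en-1-yl)-2H-pyran-5-carboxylate (keto ester) | COC(=O)C1=C(CC(=O)CCC=C(C)C)OC(C)(C)C=C1 | intermediate (not isolated)
10 | 2,2-dimethyl-6-(3-methylbut-2-en-1-yl)-2H-chromene-5,7-diol | CC(C)=CCc1c(O)cc2OC(C)(C)C=Cc2c1O | intermediate
11 | 7-hydroxy-2,2-dimethyl-6-(3-methylbut-2-en-1-yl)-2H-chromene-5,8-dione | CC(C)=CCC1=C(O)C(=O)C2=C(C=CC(C)(C)O2)C1=O | intermediate
12 | tert-butyl 2-methylbut-3-en-2-yl carbonate | CC(C)(C)OC(=O)OC(C)(C)C=C | intermediate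
13 | 2,3,4-trihydroxybenzaldehyde | O=Cc1ccc(O)c(O)c1O | starting material
14 | 2-hydroxy-3,4-bis[(2-methylbut-3-en-2-yl)oxy]benzaldehyde | O=Cc1ccc(OC(C)(C)C=C)c(OC(C)(C)C=C)c1O | intermediate
15 | 4,5-bis[(2-methylbut-3-en-2-yl)oxy]-3,6-dioxocyclohexa-1,4-diene-1-carbaldehyde (formylquinone) | O=CC1=CC(=O)C(OC(C)(C)C=C)=C(OC(C)(C)C=C)C1=O | intermediate (not isolated)
16 | 2,5-dihydroxy-3,4-bis[(2-methylbut-3-en-2-yl)oxy]benzaldehyde | O=Cc1cc(O)c(OC(C)(C)C=C)c(OC(C)(C)C=C)c1O | intermediate
17 | 2,5-bis[(tert-butyldimethylsilyl)oxy]-3,4-bis[(2-methylbut-3-en-2-yl)oxy]benzaldehyde | O=Cc1cc(O[Si](C)(C)C(C)(C)C)c(OC(C)(C)C=C)c(OC(C)(C)C=C)c1O[Si](C)(C)C(C)(C)C | intermediate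
18 | rac-2,5-bis[(tert-butyldimethylsilyl)oxy]-3-(3-methylbut-2-en-1-yl)-3-[(2-methylbut-3-en-2-yl)oxy]-4-oxocyclohexa-1,5-diene-1-carbaldehyde (Claisen dienone, racemic) | O=CC1=C(O[Si](C)(C)C(C)(C)C)C(CC=C(C)C)(OC(C)(C)C=C)C(=O)C(O[Si](C)(C)C(C)(C)C)=C1 | intermediate (not isolated)
19 | rac-(1R*,3R*,6S*,7S*)-1,7-bis[(tert-butyldimethylsilyl)oxy]-5,5-dimethyl-3-(3-methylbut-2-en-1-yl)-2-oxo-4-oxatricyclo[4.3.1.0^3,7]dec-8-ene-8-carbaldehyde (racemic; enantiomer carried on is drawn) | O=CC1=C[C@]2(O[Si](C)(C)C(C)(C)C)C[C@H]3C(C)(C)O[C@@](CC=C(C)C)(C2=O)[C@@]13O[Si](C)(C)C(C)(C)C | intermediate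
20 | (1R,2R)-N,N'-dimethyl-1,2-diphenylethane-1,2-diamine | CN[C@H](c1ccccc1)[C@H](NC)c1ccccc1 | starting material
21 | (1R,3R,6S,7S)-1,7-bis[(tert-butyldimethylsilyl)oxy]-8-[(4R,5R)-1,3-dimethyl-4,5-diphenylimidazolidin-2-yl]-5,5-dimethyl-3-(3-methylbut-2-en-1-yl)-4-oxatricyclo[4.3.1.0^3,7]dec-8-en-2-one | CN4C(C1=C[C@]2(O[Si](C)(C)C(C)(C)C)C[C@H]3C(C)(C)O[C@@](CC=C(C)C)(C2=O)[C@@]13O[Si](C)(C)C(C)(C)C)N(C)[C@H](c5ccccc5)[C@H]4c5ccccc5 | intermediate
22 | (1R,3R,6S,7S)-1,7-bis[(tert-butyldimethylsilyl)oxy]-5,5-dimethyl-3-(3-methylbut-2-en-1-yl)-2-oxo-4-oxatricyclo[4.3.1.0^3,7]dec-8-ene-8-carbaldehyde | O=CC1=C[C@]2(O[Si](C)(C)C(C)(C)C)C[C@H]3C(C)(C)O[C@@](CC=C(C)C)(C2=O)[C@@]13O[Si](C)(C)C(C)(C)C | intermediate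
23 | (1R,3R,6S,7S)-1,7-bis[(tert-butyldimethylsilyl)oxy]-5,5-dimethyl-3-(3-methylbut-2-en-1-yl)-2-oxo-4-oxatricyclo[4.3.1.0^3,7]dec-8-ene-8-carboxylic acid | OC(=O)C1=C[C@]2(O[Si](C)(C)C(C)(C)C)C[C@H]3C(C)(C)O[C@@](CC=C(C)C)(C2=O)[C@@]13O[Si](C)(C)C(C)(C)C | intermediate
24 | (1R,3R,6R,7S)-1,7-dihydroxy-5,5-dimethyl-3-(3-methylbut-2-en-1-yl)-2-oxo-4-oxatricyclo[4.3.1.0^3,7]dec-8-ene-8-carboxylic acid | OC(=O)C1=C[C@]2(O)C[C@H]3C(C)(C)O[C@@](CC=C(C)C)(C2=O)[C@@]13O | intermediate
25 | 2,2-dimethyl-6-(3-methylbut-2-en-1-yl)-5,8-dioxo-5,8-dihydro-2H-chromen-7-yl (1R,3R,6R,7S)-1,7-dihydroxy-5,5-dimethyl-3-(3-methylbut-2-en-1-yl)-2-oxo-4-oxatricyclo[4.3.1.0^3,7]dec-8-ene-8-carboxylate (acyloxyquinone) | CC(C)=CCC1=C(OC(=O)C2=C[C@]3(O)C[C@H]4C(C)(C)O[C@@](CC=C(C)C)(C3=O)[C@@]24O)C(=O)C2=C(C=CC(C)(C)O2)C1=O | intermediate (not isolated)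
26 | CNP0222516.1: spiro ketal-lactone of the cage hydroxy acid with the pyranoquinone ring, configuration as in the SMILES | CC(C)=CC[C@H]1C(=O)C2=C(OC(C)(C)C=C2)C(=O)[C@@]12OC(=O)C1=C[C@]3(O)C[C@H]4C(C)(C)O[C@@](CC=C(C)C)(C3=O)[C@@]14O2 | target

Total step count: 14. Longest linear sequence: 10 steps (5 → 12 → 14 → 16 → 17 → 19 → 21 → 22 → 23 → 24 → 26; steps 5–14).

Steps most likely to fail

1. Step 14 (esterification/spiroketalisation). Three things may go wrong: acyl transfer to the wrong oxygen of the ambident hydroxyquinone anion; cleavage of the activated quinonyl ester by DMAP or moisture before the hindered tertiary alcohol has added; and incomplete equilibration at the two new centres. The fallback sets out from 10 and 24 and comes back at 26. The acid is first bound as a robust aryl ester by DCC/DMAP acylation of the less hindered 7-OH of chromenediol 10, which should give 5-hydroxy-chromen-7-yl ester F1. Teuber oxidation of the remaining 5-OH phenol (Fremy's salt, pH 6 buffer) then unveils acyloxyquinone 25 only at the very end and under neutral conditions, where the tertiary alcohol should add to give 26 (a trace of Et3N to complete equilibration).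

2. Step 7 (Teuber oxidation of a salicylaldehyde). Hydrogen abstraction from the formyl-chelated, electron-poor phenol may be slow, and the electrophilic formylquinone may decompose before it is reduced. The fallback sets out from 14 and comes back at 17. NaBH4 reduction removes the deactivating and chelating formyl group and should give benzyl alcohol F2. Fremy's salt followed by dithionite then oxidises the now electron-rich phenol to hydroquinone F3. Per-silylation (TBSCl, imidazole) gives tris-silyl ether F4; PPTS in MeOH cleaves only the primary benzylic silyl ether to give benzylic alcohol F5; MnO2 oxidation returns aldehyde 17.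

3. Step 10 (resolution through the aminal). Condensation at the hindered, conjugated formyl group may stay incomplete, or the two diastereomers may co-elute. The fallback sets out from 19 and comes back at 23. Pinnick oxidation of racemic 19 should give racemic acid F6. Fractional crystallisation of its salt with (S)-1-phenylethylamine (or with the antipode, whichever gives the less soluble salt of the required enantiomer) should provide ammonium salt F7, and acidification (aq. KHSO4/EtOAc) releases 23.

Further compounds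
F1 | step 14 | 5-hydroxy-2,2-dimethyl-6-(3-methylbut-2-en-1-yl)-2H-chromen-7-yl (1R,3R,6R,7S)-1,7-dihydroxy-5,5-dimethyl-3-(3-methylbut-2-en-1-yl)-2-oxo-4-oxatricyclo[4.3.1.0^3,7]dec-8-ene-8-carboxylate | CC(C)=CCc1c(O)c2C=CC(C)(C)Oc2cc1OC(=O)C1=C[C@]2(O)C[C@H]3C(C)(C)O[C@@](CC=C(C)C)(C2=O)[C@@]13O
F2 | step 7 | 2-(hydroxymethyl)-5,6-bis[(2-methylbut-3-en-2-yl)oxy]phenol | OCc1ccc(OC(C)(C)C=C)c(OC(C)(C)C=C)c1O
F3 | step 7 | 2-(hydroxymethyl)-5,6-bis[(2-methylbut-3-en-2-yl)oxy]benzene-1,4-diol | OCc1cc(O)c(OC(C)(C)C=C)c(OC(C)(C)C=C)c1O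
F4 | step 7 | tert-butyl({2,5-bis[(tert-butyldimethylsilyl)oxy]-3,4-bis[(2-methylbut-3-en-2-yl)oxy]phenyl}methoxy)dimethylsilane | CC(C)(C)[Si](C)(C)OCc1cc(O[Si](C)(C)C(C)(C)C)c(OC(C)(C)C=C)c(OC(C)(C)C=C)c1O[Si](C)(C)C(C)(C)C
F5 | step 7 | {2,5-bis[(tert-butyldimethylsilyl)oxy]-3,4-bis[(2-methylbut-3-en-2-yl)oxy]phenyl}methanol | OCc1cc(O[Si](C)(C)C(C)(C)C)c(OC(C)(C)C=C)c(OC(C)(C)C=C)c1O[Si](C)(C)C(C)(C)C
F6 | step 10 | rac-(1R*,3R*,6S*,7S*)-1,7-bis[(tert-butyldimethylsilyl)oxy]-5,5-dimethyl-3-(3-methylbut-2-en-1-yl)-2-oxo-4-oxatricyclo[4.3.1.0^3,7]dec-8-ene-8-carboxylic acid (racemic; one enantiomer drawn) | OC(=O)C1=C[C@]2(O[Si](C)(C)C(C)(C)C)C[C@H]3C(C)(C)O[C@@](CC=C(C)C)(C2=O)[C@@]13O[Si](C)(C)C(C)(C)C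
F7 | step 10 | (S)-1-phenylethylammonium (1R,3R,6S,7S)-1,7-bis[(tert-butyldimethylsilyl)oxy]-5,5-dimethyl-3-(3-methylbut-2-en-1-yl)-2-oxo-4-oxatricyclo[4.3.1.0^3,7]dec-8-ene-8-carboxylate | C[C@H]([NH3+])c1ccccc1.[O-]C(=O)C1=C[C@]2(O[Si](C)(C)C(C)(C)C)C[C@H]3C(C)(C)O[C@@](CC=C(C)C)(C2=O)[C@@]13O[Si](C)(C)C(C)(C)C
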